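## Retrosynthetic overview
1. The quinone comes from a 2,6-disubstituted phenol by para-oxidation in the last step. The arene is o-cresol, joined through its free ortho carbon to an isoprene-derived (E)-C5 allyl sulfone.
2. The C(=O)–CH2 bond of the side-chain ketone comes from acylation of that allyl sulfone carbanion. The sulfonyl group is then removed reductively.
3. The 1,5-diketone comes from retro-aldol (De Mayo) opening of a cyclobutane-fused 1,3-dioxan-4-one, triggered by the same acylation.
4. The cyclobutane comes from a [2+2] photocycloaddition of C2v-symmetric 1,2-dimethylcyclopentene to a menthone-derived spiro-dioxinone that already carries the 3-methylbut-2-enyl group. Both quaternary centres arise in this step.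
5. Ring order: dioxinone first (acylketene + menthone), then cyclobutane (light), then both temporary rings are opened together. The cyclopentane and the six-membered carbocycle are bought, and the latter becomes the quinone at the end.

Assumption: every compound marked "starting material" in the list, including the C7 alkene and the C6 acid, is taken as a catalogue chemical.

## Route

Step 1
Reactants: 1 4-methylpent-3-enoic acid; 2 2,2-dimethyl-1,3-dioxane-4,6-dione (Meldrum's acid)
Product: 3 5-(1-hydroxy-4-methylpent-3-en-1-ylidene)-2,2-dimethyl-1,3-dioxane-4,6-dione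
Conditions: DCC, DMAP, CH2Cl2, 0 °C to rt
Reagents that add atoms: none
Why: Carbodiimide-mediated C-acylation of Meldrum's acid, mild enough to leave the trisubstituted β,γ-alkene out of conjugation; no stereocentre is formed.

Step 2
Reactants: 3 acyl Meldrum's acid; 4 (−)-menthone
Product: 6 (6R,7S,10R)-7-isopropyl-10-methyl-2-(3-methylbut-2-en-1-yl)-1,5-dioxaspiro[5.5]undec-2-en-4-one, via acylketene 5 (not isolated)
Conditions: 4 (3 equiv), toluene, 110 °C, N2 sweep; chromatography
Reagents that add atoms: none
Why: Thermal fragmentation of the acyl Meldrum's acid gives acylketene 5, which the menthone C=O traps in a hetero-Diels–Alder [4+2]; the spiro centre forms as a roughly 1:1, separable pair of epimers, the (6R) epimer (enol-ether oxygen axial on the menthane chair) is kept, and the other is re-equilibrated under the same conditions.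

Step 3
Reactants: 6 spiro-dioxinone; 7 1,2-dimethylcyclopent-1-ene
Product: 8 (1R,2S,5R,1'R,2'R,7'R,8'R)-2-isopropyl-5,1',8'-trimethyl-2'-(3-methylbut-2-en-1-yl)spiro[cyclohexane-1,4'-[3,5]dioxatricyclo[6.3.0.0(2,7)]undecan]-6'-one (cis-anti-cis)
Conditions: hν (300 nm, Pyrex), 7 (10 equiv), EtOAc, −40 °C
Reagents that add atoms: none
Why: Enone–alkene [2+2] photocycloaddition (the cycloaddition half of an asymmetric De Mayo reaction, known for menthone-derived spiro-dioxinones): the triplet dioxinone adds to the C2v-symmetric alkene from the face on the side of the C11 methylene, the other face being covered by C7 and its isopropyl group, and with the carbocycle turned away from the heterocycle (cis-anti-cis), so the two equivalent alkene carbons become the (R,R) vicinal quaternary centres with cis methyl groups in one event, the one-carbon tether keeps the side-chain alkene out of reach of an intramolecular [2+2], and minor diastereomers are removed by chromatography and crystallisation.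

Step 4
Reactants: 9 isoprene; 10 benzenesulfonyl chloride
Product: 11 {[(2E)-4-chloro-2-methylbut-2-en-1-yl]sulfonyl}benzene
Conditions: CuCl (5 mol %), Et3N·HCl (5 mol %), MeCN, 90 °C, sealed tube; recrystallisation
Reagents that add atoms: none
Why: Copper-catalysed atom-transfer radical addition (Kharasch-type chlorosulfonylation): the sulfonyl radical adds to the CH2 terminus next to the methyl-bearing carbon to give the more substituted allyl radical, CuCl2 returns chlorine to the primary terminus, and the transoid radical gives the (E)-1,4-adduct, which is purified by crystallisation.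

Step 5
Reactants: 12 o-cresol; 11 chloro sulfone
Product: 14 2-methyl-6-[(2E)-3-methyl-4-(phenylsulfonyl)but-2-en-1-yl]phenol, via sodium 2-methylphenolate 13 (not isolated)
Conditions: NaH (1.0 equiv), toluene, 0 °C to rt; then 11, 60 °C
Reagents that add atoms: none
Why: Ortho-C-allylation of an ambident phenoxide: the tight sodium ion pair in non-polar toluene shields oxygen and delivers the primary allylic chloride (SN2, no allyl shift) to the only free ortho carbon, with the E-alkene untouched.

Step 6
Reactants: 8 photoadduct; 14 phenol sulfone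
Product: 18 2-[(2E)-6-[(1R,2R)-1,2-dimethyl-2-(4-methylpent-3-enoyl)cyclopentyl]-3-methyl-5-oxohex-2-en-1-yl]-6-methylphenol, via dilithiated sulfone 15 (not isolated), via lithium cyclobutanolate 16 (not isolated), via beta-keto sulfone 17 (not isolated)
Conditions: 14 (2.2 equiv), n-BuLi (4.4 equiv), THF, −78 °C; 8, −78 to 0 °C; AcOH, MeOH, −78 °C; SmI2, THF, −78 °C
Reagents that add atoms: none
Why: Proposed new method: the allyl sulfone carbanion of 15 attacks through its α-carbon the acylal-type lactone carbonyl of 8, the tetrahedral intermediate expels the hemiketal oxygen, which sheds (−)-menthone to leave cyclobutanolate 16, a strain-driven retro-aldol (De Mayo fragmentation) unveils both ketones while the charge settles as the non-nucleophilic β-keto sulfone anion (so no aldol or retro-Michael can touch the quaternary centres), and after protonation SmI2 cleaves the C–S bond of 17 through a samarium dienolate that is protonated at the α-carbon and keeps the (E)-β,γ-alkene; the closest known reaction types are ester acylation of sulfonyl carbanions, alkoxide-induced fragmentation of dioxinone photoadducts, and SmI2 desulfonylation of β-keto sulfones.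

Step 7
Reactants: 18 phenol diketone
Product: 19 2-[(2E)-6-[(1R,2R)-1,2-dimethyl-2-(4-methylpent-3-enoyl)cyclopentyl]-3-methyl-5-oxohex-2-en-1-yl]-6-methylcyclohexa-2,5-diene-1,4-dione (CNP0111393.1)
Conditions: (KSO3)2NO (2.5 equiv), KH2PO4, acetone–H2O, rt
Reagents that add atoms: potassium nitrosodisulfonate (KSO3)2NO (Fremy's salt), [K+].[K+].[O]N(S(=O)(=O)[O-])S(=O)(=O)[O-]
Why: Teuber oxidation: one nitroxyl radical abstracts the phenolic hydrogen and a second adds at the free para carbon, and collapse gives the p-quinone and dearomatises the cresol ring at near-neutral pH, where the β,γ-unsaturated ketones, the alkenes and the quaternary centres are inert.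

## Compound list
1 | 4-methylpent-3-enoic acid | CC(C)=CCC(=O)O | starting material
2 | Meldrum's acid | CC1(C)OC(=O)CC(=O)O1 | starting material
3 | 5-(1-hydroxy-4-methylpent-3-en-1-ylidene)-2,2-dimethyl-1,3-dioxane-4,6-dione | CC(C)=CCC(O)=C1C(=O)OC(C)(C)OC1=O | intermediate
4 | (−)-menthone, (2S,5R)-2-isopropyl-5-methylcyclohexan-1-one | CC(C)[C@@H]1CC[C@@H](C)CC1=O | starting material
5 | (4-methylpent-3-enoyl)ketene | CC(C)=CCC(=O)C=C=O | intermediate
6 | (6R,7S,10R)-7-isopropyl-10-methyl-2-(3-methylbut-2-en-1-yl)-1,5-dioxaspiro[5.5]undec-2-en-4-one | CC(C)[C@@H]1CC[C@@H](C)C[C@@]12OC(=O)C=C(CC=C(C)C)O2 | intermediate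
7 | 1,2-dimethylcyclopent-1-ene | CC1=C(C)CCC1 | starting material
8 | cis-anti-cis photoadduct: a 6-4-5 tricycle (dioxanone, cyclobutane, cyclopentane) with a spiro-menthane acetal; both angular methyls lie on the cyclobutane face that carries the ring oxygen and the lactone carbonyl; all four cyclobutane carbons are R | CC(C)[C@@H]1CC[C@@H](C)C[C@@]12OC(=O)[C@@H]3[C@@]4(C)CCC[C@@]4(C)[C@]3(CC=C(C)C)O2 | intermediate
9 | isoprene | C=CC(C)=C | starting material
10 | benzenesulfonyl chloride | O=S(=O)(Cl)c1ccccc1 | starting material
11 | {[(2E)-4-chloro-2-methylbut-2-en-1-yl]sulfonyl}benzene | ClC/C=C(C)/CS(=O)(=O)c1ccccc1 | intermediate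
12 | o-cresol | Cc1ccccc1O | starting material
13 | sodium 2-methylphenolate | [Na+].[O-]c1ccccc1C | intermediate
14 | 2-methyl-6-[(2E)-3-methyl-4-(phenylsulfonyl)but-2-en-1-yl]phenol | Cc1cccc(C/C=C(C)/CS(=O)(=O)c2ccccc2)c1O | intermediate
15 | O,C-dilithio derivative of 14 | [Li+].[Li+].Cc1cccc(C/C=C(C)/[CH-]S(=O)(=O)c2ccccc2)c1[O-] | intermediate
16 | dilithium cyclobutanolate (acylated, menthone lost, cyclobutane still closed; sulfonyl-bearing carbon undefined) | [Li+].[Li+].[O-][C@@]1(CC=C(C)C)[C@]2(C)CCC[C@]2(C)[C@H]1C(=O)C(S(=O)(=O)c1ccccc1)/C(C)=C/Cc1cccc(C)c1[O-] | intermediate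
17 | 2-[(2E)-6-[(1R,2R)-1,2-dimethyl-2-(4-methylpent-3-enoyl)cyclopentyl]-3-methyl-5-oxo-4-(phenylsulfonyl)hex-2-en-1-yl]-6-methylphenol (epimers at C4) | CC(C)=CCC(=O)[C@]1(C)CCC[C@]1(C)CC(=O)C(S(=O)(=O)c1ccccc1)/C(C)=C/Cc1cccc(C)c1O | intermediate
18 | 2-[(2E)-6-[(1R,2R)-1,2-dimethyl-2-(4-methylpent-3-enoyl)cyclopentyl]-3-methyl-5-oxohex-2-en-1-yl]-6-methylphenol | CC(C)=CCC(=O)[C@]1(C)CCC[C@]1(C)CC(=O)C/C(C)=C/Cc1cccc(C)c1O | intermediate
19 | CNP0111393.1 | CC(C)=CCC(=O)[C@]1(C)CCC[C@]1(C)CC(=O)C/C(C)=C/CC1=CC(=O)C=C(C)C1=O | target

## Step count and risks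
Total: 7 steps. Longest linear sequence: 5 steps (1, 2, 3, 6, 7). Steps 4 and 5 build the second fragment.

**Step 3 (highest risk).** Three things can go wrong:
- The side-chain alkene of 6 may divert the excited dioxinone.
- Biradical disproportionation can compete with ring closure on a tetrasubstituted alkene.
- Face selectivity and anti selectivity must both hold, so the configuration of crystalline 8 is checked by X-ray before going on.

The fallback sets out from 4 and 7 and rejoins the route at 17. It brings in the side-chain alkene only after the photochemistry. Thermolysis of commercial 2,2,6-trimethyl-4H-1,3-dioxin-4-one in the presence of 4 gives, through acetylketene F1, the 2-methyl spiro-dioxinone F2. Irradiation of F2 with 7 gives the methyl photoadduct F3. Opening F3 with dianion 15 passes through the methyl cyclobutanolate F4 and gives the methyl ketone β-keto sulfone F5, whose side-chain ketone stays masked as its stabilised anion. With LiN(SiMe3)2 (4.2 equiv), the last-formed and most reactive methyl-ketone enolate is alkenylated with 1-bromo-2-methylprop-1-ene under Pd2(dba)3/Q-Phos catalysis (enolate α-alkenylation). α-Protonation of the resulting dienolate gives 17, which is reduced with SmI2 as in step 6.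

**Step 6.** The secondary sulfonyl carbanion may be too bulky for the hindered lactone carbonyl of 8. The fallback sets out from 8 and rejoins at 17. It lowers the oxidation level first. i-Bu2AlH (1.05 equiv, CH2Cl2, −78 °C) reduces the lactone while both ketones are still masked. Work-up releases 4 and, after retro-aldol, the keto aldehyde F6. Dianion 15 adds at −78 °C to the unhindered aldehyde in preference to the neopentyl ketone and gives the β-hydroxy sulfone F7. NaHCO3-buffered Dess–Martin oxidation then gives 17.

**Step 5.** O-allylation, or phenoxide-induced loss of HCl from 11, may dominate. The fallback sets out from 12 and 11 and rejoins at 14. It replaces the ambident phenoxide with a carbon–metal nucleophile. Compound 12 is protected (MOMCl, i-Pr2NEt) as the MOM ether F8. F8 is lithiated ortho to the OMOM group (n-BuLi, TMEDA, Et2O, 0 °C) to the aryllithium F9, which is transmetalated with ZnCl2 to the non-basic arylzinc chloride F10. F10 is coupled with 11 under Pd(PPh3)4 catalysis (Negishi allylation through a zerovalent palladium cycle, bond formation at the primary allyl terminus, E geometry kept) to give the MOM-protected sulfone F11. HCl in MeOH then gives 14.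

## Further compounds
F1 | step 3 | acetylketene | CC(=O)C=C=O
F2 | step 3 | (6R,7S,10R)-7-isopropyl-2,10-dimethyl-1,5-dioxaspiro[5.5]undec-2-en-4-one | CC(C)[C@@H]1CC[C@@H](C)C[C@@]12OC(=O)C=C(C)O2
F3 | step 3 | methyl photoadduct (2'-methyl analogue of 8, same configuration) | CC(C)[C@@H]1CC[C@@H](C)C[C@@]12OC(=O)[C@@H]3[C@@]4(C)CCC[C@@]4(C)[C@]3(C)O2
F4 | step 3 | methyl cyclobutanolate (methyl analogue of 16) | [Li+].[Li+].[O-][C@@]1(C)[C@]2(C)CCC[C@]2(C)[C@H]1C(=O)C(S(=O)(=O)c1ccccc1)/C(C)=C/Cc1cccc(C)c1[O-]
F5 | step 3 | 2-[(2E)-6-[(1R,2R)-2-acetyl-1,2-dimethylcyclopentyl]-3-methyl-5-oxo-4-(phenylsulfonyl)hex-2-en-1-yl]-6-methylphenol | CC(=O)[C@]1(C)CCC[C@]1(C)CC(=O)C(S(=O)(=O)c1ccccc1)/C(C)=C/Cc1cccc(C)c1O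
F6 | step 6 | 2-[(1R,2R)-1,2-dimethyl-2-(4-methylpent-3-enoyl)cyclopentyl]acetaldehyde | CC(C)=CCC(=O)[C@]1(C)CCC[C@]1(C)CC=O
F7 | step 6 | 2-[(2E)-6-[(1R,2R)-1,2-dimethyl-2-(4-methylpent-3-enoyl)cyclopentyl]-5-hydroxy-3-methyl-4-(phenylsulfonyl)hex-2-en-1-yl]-6-methylphenol | CC(C)=CCC(=O)[C@]1(C)CCC[C@]1(C)CC(O)C(S(=O)(=O)c1ccccc1)/C(C)=C/Cc1cccc(C)c1O
F8 | step 5 | 1-(methoxymethoxy)-2-methylbenzene | COCOc1ccccc1C
F9 | step 5 | [2-(methoxymethoxy)-3-methylphenyl]lithium | [Li]c1cccc(C)c1OCOC
F10 | step 5 | [2-(methoxymethoxy)-3-methylphenyl]zinc chloride | Cl[Zn]c1cccc(C)c1OCOC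
F11 | step 5 | 2-(methoxymethoxy)-1-methyl-3-[(2E)-3-methyl-4-(phenylsulfonyl)but-2-en-1-yl]benzene | COCOc1c(C)cccc1C/C=C(C)/CS(=O)(=O)c1ccccc1
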